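## The problem

Compound 30 (CNP0110281.1) is a caged acylphloroglucinol. Its core is a cyclohexane-1,3,5-trione whose three sp3 carbons are all quaternary: one carries the geranyl chain, one the benzoyl group, and the third is a spiro carbon shared with a 2,2-dimethylcyclopentanone. A CH2–CH–C(CH3)2 bridge joins the geranyl-bearing carbon to the benzoyl-bearing carbon (a bicyclo[3.3.1]nonane). The bridge CH is tied through one more CH2 to the ring-fusion CH of the cyclopentanone, which closes a seven-membered ring and makes the skeleton a homoadamantane with a fused cyclopentanone.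

Of the five stereocentres only two are independent. One is the ring-fusion CH. The other is the spiro carbon relative to it, that is, which of the two carbonyl groups on the spiro carbon lies cis to the CH2 arm of the neighbouring CH and must therefore become the carbonyl next to the geranyl-bearing carbon. Once the bridge sits on the face of the trione ring that carries the ring-fusion CH, the cage locks the geranyl-bearing carbon, the bridge CH and the benzoyl-bearing carbon. The CH can therefore control everything else, first through a ring constraint and then by shielding one face.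

The bond between the benzoyl-bearing carbon and C(CH3)2 joins two fully substituted carbons and is realistically made only by capture of a tertiary cation by the triketone enol. The finished tetraketone has no enolisable position in its six-membered ring and is open to retro-Claisen cleavage by alkoxides. The geranyl chain rules out hydrogenation, strong protic acid and electrophilic oxidants late in the route.

The handle for the plan is the cyclopentanone. Its spiro carbon and ring-fusion CH are neighbours, C=O and CH2 close the ring on the far side, and C(CH3)2 lies between C=O and CH. Taking out C(CH3)2 leaves a cyclobutanone that is the (2+2) adduct of a 1,1-disubstituted alkene (spiro carbon and CH2) and a ketene equivalent (C=O and CH).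

## Retrosynthesis

**30 from 28 via 29.** The bridge CH2 next to the ring-fusion CH has no function in 30, but an oxygen on it is what allows the cage to be closed by cation chemistry. The first cut is therefore a C–O bond: 30 comes from cage carbinol 28 through thionocarbonate 29. The forward steps must acylate a hindered secondary alcohol without forming an alkoxide and must reduce under neutral radical conditions that leave four ketones and two alkenes alone.

**28 from 27.** Two bonds are cut: bridge CH to carbinol carbon, and C(CH3)2 to the benzoyl-bearing carbon. This leads to spiro aldehyde 27, in which a prenyl group stands for the bridge. The cut is preferred over its neighbours because the quaternary–quaternary bond then forms by cation capture, and the cation arises simply from attack of the prenyl alkene on the activated aldehyde. Cutting the geranyl bond at this stage would demand alkylation at a bridgehead, and cutting a ring C–C(=O) bond would mean a Claisen closure against the strain of the cage. The precursor has two rings and two stereocentres fewer. The forward step requires the alkene, not the enol, to take the aldehyde, the cation to be captured at carbon, and the prenyl group to be cis to the aldehyde arm.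

**27 from 26, and 26 from 24 and 25.** Aldehyde 27 comes from alcohol 26 by oxidation. The geranyl–carbon bond of 26 is cut to give enolic spiro trione 24 and geranyl bromide 25. Geranyl is introduced last, on a carbon that already carries prenyl, because the second substituent enters anti to the hydroxymethyl arm of the ring-fusion CH. This leaves prenyl cis to that arm, as the cage closure needs. The aldehyde is made only after this carbon is quaternary, since the aldehyde would otherwise undergo aldol addition with the neighbouring enol carbon.

**24 from 19 and 22.** Two C–C(=O) bonds are cut: prenyl-bearing carbon to the carbonyl cis to the hydroxymethyl arm, and benzoyl-bearing carbon to the other carbonyl. The fragments are lactone ester 19 and prenylated diketone 22, itself made from 1-phenylbutane-1,3-dione 20 and prenyl bromide 21. Benzoylating a preformed symmetrical trione would give both spiro epimers. Here the two carbonyl arms are told apart by a ring: only the carboxyl cis to the hydroxymethyl group can lactonise, and the lactone is the more electrophilic acyl group. The forward step needs the dianion of 22 to choose the lactone over a hindered methyl ester and the cyclopentanone to be shielded as its enolate. It passes through open-chain triketone 23.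

**19 back to 15.** These are functional-group changes. Lactone 19 comes from hydroxy diester 18, released from silyl ether 17; 17 comes from diacid 16, and 16 from diol 15. The two hydroxymethyl groups of 15 are oxidised together and are distinguished only at the lactonisation.

**15 from 13, and 13 from 11 and 12.** The bond between C(CH3)2 and the ring-fusion CH is cut as the reverse of a 1,2-shift. Cyclopentanone 14, the acetonide of 15, becomes 1-isopropenylcyclobutanol 13, which comes from cyclobutanone 11 and isopropenylmagnesium bromide 12. This places the quaternary C(CH3)2 between C=O and CH without enolate alkylation next to a β-silyloxy centre. It is driven by ring strain and keeps the configuration of the migrating CH. The forward step needs the substituted ring carbon, not the CH2, to migrate and the protecting groups to survive the acid.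

**11 from 6 and 8 (key disconnection).** Both the C(=O)–CH2 bond and the CH–spiro carbon bond of 11 are cut. The fragments are the achiral alkene 8 and amide 6, whose keteniminium ion 9 adds to give iminium salt 10. The whole stereochemical problem is reduced to one centre set by a recoverable C2-symmetric amine.

**Starting materials.** Amide 6 comes from acid 3 through acid chloride 5 and trans-2,5-dimethylpyrrolidine 4. Acid 3 comes from ester 2, the silyl ether of methyl 3-hydroxypropanoate 1. Alkene 8 is the acetonide of 2-methylidenepropane-1,3-diol 7.

## Roads not taken

**Alternative 1:** The cut is at the arene–CH and CH–C(CH3)2 bonds of an aromatic precursor. In the forward step a trihydroxybenzophenone adds through its free ring carbon to a glyoxylate ester, the benzylic alcohol ionises to an ortho-quinone methide, and a tetrasubstituted silyl enol ether adds under a chiral phosphoric acid to give keto ester A1.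

- Merits: the whole trione ring with its benzoyl group is bought as one aromatic piece, the stereocentre is set by a catalyst and not by a stoichiometric auxiliary, and the arene already distinguishes the two carbonyl positions that flank the future spiro carbon. In step count to the core this road is clearly shorter than the chosen one.
- Weak points: a quinone methide with an ester on the methide carbon is an acceptor-substituted cation and is hard to generate. The stereocentre of A1 is benzylic, α to an ester and ortho to two phenols, so it can racemise by enolisation or by reversal to the quinone methide. The enol silane must form a quaternary carbon next to that centre with high selectivity. The later dearomative ring closure through the methyl ketone carbon competes with O-cyclisation onto the phenols and sets the spiro carbon only by a facial preference.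
- Comparison: against the shorter sequence, the chosen plan offers a CH centre that is never benzylic and a spiro configuration fixed by a ring constraint.

**Alternative 2:** The cut is at the bridge CH–CH2 bond and the C(CH3)2–benzoyl carbon bond. In the forward step an aluminium Lewis acid activates the aldehyde on the cyclopentanone, the prenyl alkene attacks it, and the tertiary cation is captured by the enol carbon to give cage carbinol A2.

- Merits: two rings and the remaining cage stereocentres form in one operation, and the step follows the likely biogenetic cyclisation. In this respect it is as good as anything in the chosen plan. The chosen plan in fact uses this transformation as step 15, and A2 is identical with 28.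
- Weak points as a strategy: it presupposes spiro aldehyde 27 with its two adjacent stereocentres and the correct face at the geranyl-bearing carbon, and says nothing on how they are made enantioselectively. It also leaves an oxygen that costs two steps to remove.
- Comparison: the chosen plan supplies the missing part by building the cyclopentanone with a defined CH from a (2+2) adduct, and keeps this cyclisation as the end game.

**Alternative 3:** The cut is at the spiro carbon–CH bond and the bond from the future geranyl-bearing carbon to the bridge CH2. In the forward step a phloroglucinol ketone with a tethered 1,3-diene is oxidised with a hypervalent iodine reagent, and the resulting phenoxonium ion adds across the diene through its two ortho carbons in a (4+3) mode to give tricycle A3.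

- Merits: the cyclopentanone, the seven-membered ring, the spiro carbon and the ring-fusion CH arise in one step from a flat precursor. The tether enforces their relative configuration and the arene distinguishes the carbonyl positions. On paper this is the shortest road.
- Weak points: this mode of cycloaddition has no close precedent for such a cation. The known outcomes are (5+2) or (3+2) adducts or simple nucleophilic capture. An acylated polyhydroxyarene offers several sites of oxidation, and enantiocontrol by a chiral aryl iodide in a C–C bond-forming dearomatisation is weak. A3 also still lacks the geranyl group at a bridgehead C–H, has a ring alkene that must be saturated before the last cation closure (otherwise a bridgehead alkene would result), and carries a tertiary silyl ether to ionise.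
- Comparison: the chosen plan is longer, but each step is of a known reaction type and the absolute configuration comes from a proven auxiliary.

Key step: step 5

Assumption: the cycloaddition is written for the amine enantiomer that gives the S centre of 11 (alkene anti to the keteniminium substituent, ring closure on the enamine face away from the nearer ring methyl).

Enolised triketones 24, 26 and 27 are drawn as one tautomer each. The carbinol centres of 13 and 28 are drawn as the expected or an arbitrary epimer; both centres are destroyed later.

## Route

Step 1
Reactants: 1 methyl 3-hydroxypropanoate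
Product: 2 methyl 3-{[tert-butyl(diphenyl)silyl]oxy}propanoate
Conditions: TBDPSCl, imidazole, DMF, 0 °C → rt
Reagents that add atoms: tert-butyl(chloro)diphenylsilane, CC(C)(C)[Si](Cl)(c1ccccc1)c1ccccc1
Why: Imidazole-promoted silylation of a primary alcohol; the tert-butyldiphenylsilyl ether is chosen because it survives triflic anhydride, the acid of step 7 and the oxidation of step 8, and because, unlike a benzyl ether, it offers no hydride next to oxygen for transfer to the keteniminium carbon.

Step 2
Reactants: 2 methyl 3-{[tert-butyl(diphenyl)silyl]oxy}propanoate
Product: 3 3-{[tert-butyl(diphenyl)silyl]oxy}propanoic acid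
Conditions: LiOH·H2O, THF/H2O, 0 °C → rt; then 1 M HCl to pH 3
Reagents that add atoms: lithium hydroxide, [Li+].[OH-]
Why: Ester saponification; at 0 °C hydroxide attack at the ester carbonyl is faster than β-elimination of the silyloxy group.

Step 3
Reactants: 3 3-{[tert-butyl(diphenyl)silyl]oxy}propanoic acid; 4 trans-2,5-dimethylpyrrolidine (of the handedness required to give the S centre of 11 in step 5)
Product: 6 3-{[tert-butyl(diphenyl)silyl]oxy}-1-(trans-2,5-dimethylpyrrolidin-1-yl)propan-1-one, via acid chloride 5 (not isolated)
Conditions: (COCl)2, DMF (cat.), CH2Cl2, 0 °C → rt; evaporate; then 4, Et3N, CH2Cl2, 0 °C → rt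
Reagents that add atoms: none
Why: Acid chloride formation under Vilsmeier catalysis followed by acylation of the hindered secondary amine; the acid chloride is needed because the two ring methyl groups slow direct coupling.

Step 4
Reactants: 7 2-methylidenepropane-1,3-diol
Product: 8 2,2-dimethyl-5-methylidene-1,3-dioxane
Conditions: 2,2-dimethoxypropane, PPTS (cat.), CH2Cl2, rt
Reagents that add atoms: 2,2-dimethoxypropane, COC(C)(C)OC
Why: Acid-catalysed transacetalisation to the six-membered acetonide; it ties both oxygens into one symmetrical, non-nucleophilic unit and keeps the alkene 1,1-disubstituted.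

Step 5
Reactants: 6 3-{[tert-butyl(diphenyl)silyl]oxy}-1-(trans-2,5-dimethylpyrrolidin-1-yl)propan-1-one; 8 2,2-dimethyl-5-methylidene-1,3-dioxane
Product: 11 (1S)-1-({[tert-butyl(diphenyl)silyl]oxy}methyl)-7,7-dimethyl-6,8-dioxaspiro[3.5]nonan-2-one, via keteniminium triflate 9 (not isolated), via cyclobutaniminium triflate 10 (not isolated)
Conditions: Tf2O (1.1 equiv), CH2Cl2, −20 °C; then 8 (3 equiv), 2,4,6-collidine (1.2 equiv, slow addition), −20 → 40 °C; then aq. NaHCO3, CH2Cl2, 0 °C → rt
Reagents that add atoms: water, O
Why: Triflic anhydride activates the amide oxygen and collidine removes the α-proton to give keteniminium ion 9, a heteroallene electrophilic enough to add to unactivated alkenes (Ghosez keteniminium–alkene (2+2) cycloaddition, known also for amides of C2-symmetric pyrrolidines). The CH2 carbon of 8 attacks the central carbon of 9 in the plane of the C=N π bond and anti to the silyloxymethyl group, and the tertiary cation so formed collapses onto the enamine β-carbon. The four-membered ring thus closes stepwise (or in a strongly asynchronous cycloaddition) by attack of an enamine carbon on a cation, with the enamine double bond inside the forming ring. Cation stability fixes the regiochemistry: the iminium carbon is bonded to CH2 and the substituted carbon to the quaternary centre. The single new stereocentre is controlled by the auxiliary: both iminium rotamers are identical because the amine is C2-symmetric, and the ring methyl on the side of the incoming alkene blocks one face of the enamine carbon. The step needs the alkene π bond to react in preference to the acetal oxygens, which the tertiary cation and an excess of 8 should secure. It also needs the α-centre of 10 to keep its configuration, which cold bicarbonate hydrolysis should secure; the silyl ether cannot donate a hydride. Hydrolysis turns the iminium carbon into the ketone and releases amine 4 for recovery.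

Step 6
Reactants: 11 (1S)-1-({[tert-butyl(diphenyl)silyl]oxy}methyl)-7,7-dimethyl-6,8-dioxaspiro[3.5]nonan-2-one; 12 isopropenylmagnesium bromide
Product: 13 (1S,2S)-1-({[tert-butyl(diphenyl)silyl]oxy}methyl)-7,7-dimethyl-2-(prop-1-en-2-yl)-6,8-dioxaspiro[3.5]nonan-2-ol (expected major carbinol epimer)
Conditions: CeCl3 (anhydrous), THF, −78 °C; aq. NH4Cl
Reagents that add atoms: none
Why: Organocerium 1,2-addition (Imamoto conditions) to the strained ketone suppresses enolisation, and with it epimerisation and β-elimination of the silyloxy group; attack anti to the side chain is expected, but the new carbinol centre is lost in step 7.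

Step 7
Reactants: 13 (1S,2S)-1-({[tert-butyl(diphenyl)silyl]oxy}methyl)-7,7-dimethyl-2-(prop-1-en-2-yl)-6,8-dioxaspiro[3.5]nonan-2-ol
Product: 15 (3R)-3-({[tert-butyl(diphenyl)silyl]oxy}methyl)-4,4-bis(hydroxymethyl)-2,2-dimethylcyclopentan-1-one, via spiro acetonide cyclopentanone 14 (not isolated)
Conditions: p-TsOH (0.2 equiv), CH2Cl2, 0 °C → rt; then MeOH, rt
Reagents that add atoms: none
Why: Protonation of the isopropenyl group gives a tertiary cation next to the carbinol, and strain-driven 1,2-shift of a ring carbon gives the 2,2-dimethylcyclopentanone (acid-promoted semipinacol ring expansion of a 1-alkenylcyclobutanol). The more substituted ring carbon migrates with retention, so the CH centre is carried over unchanged, and methanol is added only after the shift so that no free hydroxyl can trap the cation before the acetonide is exchanged off.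

Step 8
Reactants: 15 (3R)-3-({[tert-butyl(diphenyl)silyl]oxy}methyl)-4,4-bis(hydroxymethyl)-2,2-dimethylcyclopentan-1-one
Product: 16 (2S)-2-({[tert-butyl(diphenyl)silyl]oxy}methyl)-3,3-dimethyl-4-oxocyclopentane-1,1-dicarboxylic acid
Conditions: TEMPO (cat.), NaClO2, NaOCl (cat.), MeCN/NaH2PO4–Na2HPO4 buffer (pH 6.7), 35 °C; then acidify to pH 3
Reagents that add atoms: sodium chlorite, [Na+].[O-]Cl=O
Why: Nitroxyl-catalysed oxidation of primary alcohols with chlorite as terminal oxidant takes both neopentyl alcohols through the aldehydes to the acids near neutral pH, where loss of formaldehyde by retro-aldol is slow; ketone and silyl ether are inert.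

Step 9
Reactants: 16 (2S)-2-({[tert-butyl(diphenyl)silyl]oxy}methyl)-3,3-dimethyl-4-oxocyclopentane-1,1-dicarboxylic acid
Product: 17 dimethyl (2S)-2-({[tert-butyl(diphenyl)silyl]oxy}methyl)-3,3-dimethyl-4-oxocyclopentane-1,1-dicarboxylate
Conditions: MeI, K2CO3, DMF, rt
Reagents that add atoms: iodomethane, CI
Why: O-Alkylation of the dicarboxylate with iodomethane; carbonate is too weak a base to enolise the cyclopentanone, so no C-methylation is expected.

Step 10
Reactants: 17 dimethyl (2S)-2-({[tert-butyl(diphenyl)silyl]oxy}methyl)-3,3-dimethyl-4-oxocyclopentane-1,1-dicarboxylate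
Product: 19 methyl (3aR,6aS)-6,6-dimethyl-3,5-dioxohexahydro-1H-cyclopenta[c]furan-3a-carboxylate, via hydroxy diester 18 (not isolated)
Conditions: HF·pyridine, THF, 0 °C → rt; then PPTS (cat.), toluene, 60 °C
Reagents that add atoms: none
Why: Fluoride desilylation frees the primary alcohol, which lactonises only with the cis ester because a trans-fused bicyclo[3.3.0] lactone is too strained; this ring constraint fixes the spiro carbon as a stereocentre and marks the cis carbonyl as the one that will adjoin the geranyl-bearing carbon.

Step 11
Reactants: 20 1-phenylbutane-1,3-dione; 21 1-bromo-3-methylbut-2-ene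
Product: 22 7-methyl-1-phenyloct-6-ene-1,3-dione
Conditions: LiN(iPr)2 (2.1 equiv), THF, −78 → 0 °C; then 21 (1.0 equiv), 0 °C; aq. HCl
Reagents that add atoms: none
Why: Alkylation of a β-diketone dianion at its terminal, more basic carbon (Hauser–Harris dianion alkylation); bringing the prenyl group in here avoids a late mono- versus dialkylation problem on the ring.

Step 12
Reactants: 19 methyl (3aR,6aS)-6,6-dimethyl-3,5-dioxohexahydro-1H-cyclopenta[c]furan-3a-carboxylate; 22 7-methyl-1-phenyloct-6-ene-1,3-dione
Product: 24 (1S,5S)-9-benzoyl-6,8-dihydroxy-1-(hydroxymethyl)-2,2-dimethyl-7-(3-methylbut-2-en-1-yl)spiro[4.5]deca-6,8-diene-3,10-dione, via open-chain triketone ester 23 (not isolated)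
Conditions: 19, LiN(iPr)2 (1.05 equiv), THF, −78 °C; then dilithio-22 (2.2 equiv, from 22 and LiN(iPr)2), −78 °C → rt, then 50 °C; cold 1 M HCl to pH 3–4
Reagents that add atoms: none
Why: The cyclopentanone is first masked as its enolate. The terminal carbanion of the dianion then acylates the strained lactone in preference to the hindered methyl ester (Claisen condensation of a β-diketone dianion), and the enolate of the resulting triketone closes onto the ester (Dieckmann cyclisation) to give the 2-acylcyclohexane-1,3,5-trione. Because the lactone carbonyl takes the prenyl-bearing carbon, the configuration of the spiro carbon follows from step 10.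

Step 13
Reactants: 24 (1S,5S)-9-benzoyl-6,8-dihydroxy-1-(hydroxymethyl)-2,2-dimethyl-7-(3-methylbut-2-en-1-yl)spiro[4.5]deca-6,8-diene-3,10-dione; 25 (2E)-1-bromo-3,7-dimethylocta-2,6-diene (geranyl bromide)
Product: 26 (1S,5R,7S)-9-benzoyl-7-[(2E)-3,7-dimethylocta-2,6-dien-1-yl]-10-hydroxy-1-(hydroxymethyl)-2,2-dimethyl-7-(3-methylbut-2-en-1-yl)spiro[4.5]dec-9-ene-3,6,8-trione
Conditions: LiN(SiMe3)2 (2.0 equiv), THF, −78 → 0 °C; then 25 (1.1 equiv), 0 °C → rt; aq. NH4Cl
Reagents that add atoms: none
Why: C-Alkylation of the dianion of the vinylogous acid at the ring carbon that does not carry the acyl group, as in alkylative dearomatisation of acylphloroglucinols. The hydroxymethyl arm lies over the face of that carbon cis to the ring-fusion CH, so geranyl bromide should enter from the opposite face and leave the prenyl group cis to the arm. Two equivalents of base leave the alcohol protonated and so avoid retro-Claisen opening.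

Step 14
Reactants: 26 (1S,5R,7S)-9-benzoyl-7-[(2E)-3,7-dimethylocta-2,6-dien-1-yl]-10-hydroxy-1-(hydroxymethyl)-2,2-dimethyl-7-(3-methylbut-2-en-1-yl)spiro[4.5]dec-9-ene-3,6,8-trione
Product: 27 (1S,5R,7S)-9-benzoyl-7-[(2E)-3,7-dimethylocta-2,6-dien-1-yl]-10-hydroxy-2,2-dimethyl-7-(3-methylbut-2-en-1-yl)-3,6,8-trioxospiro[4.5]dec-9-ene-1-carbaldehyde
Conditions: Dess–Martin periodinane, NaHCO3, CH2Cl2, 0 °C → rt; used without purification
Reagents that add atoms: none
Why: Buffered Dess–Martin oxidation of the primary alcohol under near-neutral conditions, which spare the alkenes and keep the α-centre of the new aldehyde from epimerising; the aldehyde is made only now because the neighbouring ring carbon is quaternary and can no longer add to it.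

Step 15
Reactants: 27 (1S,5R,7S)-9-benzoyl-7-[(2E)-3,7-dimethylocta-2,6-dien-1-yl]-10-hydroxy-2,2-dimethyl-7-(3-methylbut-2-en-1-yl)-3,6,8-trioxospiro[4.5]dec-9-ene-1-carbaldehyde
Product: 28 cage carbinol: compound 30 carrying a hydroxyl on the bridge CH2 next to the ring-fusion CH (drawn with the hydroxyl on the side of the geranyl-bearing bridgehead)
Conditions: Me2AlCl (2.5 equiv), CH2Cl2, −78 → 0 °C; aq. KNaC4H4O6 (potassium sodium tartrate)
Reagents that add atoms: none
Why: One equivalent of Me2AlCl converts the acidic enol into a chelated aluminium enolate and the rest activates the aldehyde. The prenyl alkene attacks through its CH carbon (Prins-type carbonyl–alkene cyclisation, seven-membered ring), and the tertiary cation is captured by the central carbon of the triketone enolate, as in cation–enol closures of caged acylphloroglucinols. The aldehyde arm is cis to the carbonyl that adjoins the prenyl-bearing carbon, so the enol carbon on the other side could reach it only through a trans-fused bicyclo[3.3.0] ring. The geranyl alkene is on the opposite face. The bridge CH and the benzoyl-bearing centre are set by the geometry of the cage.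

Step 16
Reactants: 28 cage carbinol
Product: 29 O-phenyl thionocarbonate of 28
Conditions: PhOC(S)Cl, pyridine, DMAP (cat.), CH2Cl2, rt
Reagents that add atoms: O-phenyl chlorothionoformate, S=C(Cl)Oc1ccccc1
Why: Thioacylation of the secondary alcohol under amine base without forming an alkoxide, which would risk retro-Claisen opening of the non-enolisable polyketone.

Step 17
Reactants: 29 O-phenyl thionocarbonate of 28
Product: 30 CNP0110281.1
Conditions: Bu3SnH, AIBN (cat.), toluene, 90 °C
Reagents that add atoms: none
Why: Barton–McCombie deoxygenation; the secondary cage radical has no strained β-bond to cleave and no alkene within reach, so hydrogen transfer from the stannane should be the only pathway, and ketones and trisubstituted alkenes are untouched.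

## Compound list

1 | methyl 3-hydroxypropanoate | COC(=O)CCO | starting material
2 | methyl 3-{[tert-butyl(diphenyl)silyl]oxy}propanoate | COC(=O)CCO[Si](c1ccccc1)(c1ccccc1)C(C)(C)C | intermediate
3 | 3-{[tert-butyl(diphenyl)silyl]oxy}propanoic acid | OC(=O)CCO[Si](c1ccccc1)(c1ccccc1)C(C)(C)C | intermediate
4 | trans-2,5-dimethylpyrrolidine (one enantiomer; pyrrolidine stereochemistry not shown here or in 6, 9 and 10) | CC1CCC(C)N1 | starting material
5 | 3-{[tert-butyl(diphenyl)silyl]oxy}propanoyl chloride | ClC(=O)CCO[Si](c1ccccc1)(c1ccccc1)C(C)(C)C | intermediate (not isolated)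
6 | 3-{[tert-butyl(diphenyl)silyl]oxy}-1-(trans-2,5-dimethylpyrrolidin-1-yl)propan-1-one | CC1CCC(C)N1C(=O)CCO[Si](c1ccccc1)(c1ccccc1)C(C)(C)C | intermediate
7 | 2-methylidenepropane-1,3-diol | C=C(CO)CO | starting material
8 | 2,2-dimethyl-5-methylidene-1,3-dioxane | C=C1COC(C)(C)OC1 | intermediate
9 | trans-1-(3-{[tert-butyl(diphenyl)silyl]oxy}prop-1-en-1-ylidene)-2,5-dimethylpyrrolidin-1-ium triflate (keteniminium triflate) | CC1CCC(C)[N+]1=C=CCO[Si](c1ccccc1)(c1ccccc1)C(C)(C)C.[O-]S(=O)(=O)C(F)(F)F | intermediate (not isolated)
10 | cyclobutaniminium triflate: iminium salt of ketone 11 with amine 4 | CC1CCC(C)[N+]1=C1CC2(COC(C)(C)OC2)[C@H]1CO[Si](c1ccccc1)(c1ccccc1)C(C)(C)C.[O-]S(=O)(=O)C(F)(F)F | intermediate (not isolated)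
11 | (1S)-1-({[tert-butyl(diphenyl)silyl]oxy}methyl)-7,7-dimethyl-6,8-dioxaspiro[3.5]nonan-2-one | O=C1CC2(COC(C)(C)OC2)[C@H]1CO[Si](c1ccccc1)(c1ccccc1)C(C)(C)C | intermediate
12 | isopropenylmagnesium bromide | C=C(C)[Mg]Br | starting material
13 | (1S,2S)-1-({[tert-butyl(diphenyl)silyl]oxy}methyl)-7,7-dimethyl-2-(prop-1-en-2-yl)-6,8-dioxaspiro[3.5]nonan-2-ol | C=C(C)[C@]1(O)CC2(COC(C)(C)OC2)[C@H]1CO[Si](c1ccccc1)(c1ccccc1)C(C)(C)C | intermediate
14 | (4R)-4-({[tert-butyl(diphenyl)silyl]oxy}methyl)-3,3,8,8-tetramethyl-7,9-dioxaspiro[4.5]decan-2-one | O=C1CC2(COC(C)(C)OC2)[C@@H](CO[Si](c3ccccc3)(c3ccccc3)C(C)(C)C)C1(C)C | intermediate (not isolated)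
15 | (3R)-3-({[tert-butyl(diphenyl)silyl]oxy}methyl)-4,4-bis(hydroxymethyl)-2,2-dimethylcyclopentan-1-one | O=C1CC(CO)(CO)[C@@H](CO[Si](c2ccccc2)(c2ccccc2)C(C)(C)C)C1(C)C | intermediate
16 | (2S)-2-({[tert-butyl(diphenyl)silyl]oxy}methyl)-3,3-dimethyl-4-oxocyclopentane-1,1-dicarboxylic acid | O=C1CC(C(=O)O)(C(=O)O)[C@@H](CO[Si](c2ccccc2)(c2ccccc2)C(C)(C)C)C1(C)C | intermediate
17 | dimethyl (2S)-2-({[tert-butyl(diphenyl)silyl]oxy}methyl)-3,3-dimethyl-4-oxocyclopentane-1,1-dicarboxylate | O=C1CC(C(=O)OC)(C(=O)OC)[C@@H](CO[Si](c2ccccc2)(c2ccccc2)C(C)(C)C)C1(C)C | intermediate
18 | dimethyl (2S)-2-(hydroxymethyl)-3,3-dimethyl-4-oxocyclopentane-1,1-dicarboxylate | O=C1CC(C(=O)OC)(C(=O)OC)[C@@H](CO)C1(C)C | intermediate (not isolated)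
19 | methyl (3aR,6aS)-6,6-dimethyl-3,5-dioxohexahydro-1H-cyclopenta[c]furan-3a-carboxylate | COC(=O)[C@@]12CC(=O)C(C)(C)[C@@H]1COC2=O | intermediate
20 | 1-phenylbutane-1,3-dione | CC(=O)CC(=O)c1ccccc1 | starting material
21 | 1-bromo-3-methylbut-2-ene (prenyl bromide) | CC(C)=CCBr | starting material
22 | 7-methyl-1-phenyloct-6-ene-1,3-dione | CC(C)=CCCC(=O)CC(=O)c1ccccc1 | intermediate
23 | open-chain triketone ester: methyl (1S,2S)-2-(hydroxymethyl)-3,3-dimethyl-4-oxo-1-[2-(3-methylbut-2-en-1-yl)-3,5-dioxo-5-phenylpentanoyl]cyclopentane-1-carboxylate (side-chain CH epimers) | COC(=O)[C@@]1(C(=O)C(CC=C(C)C)C(=O)CC(=O)c2ccccc2)CC(=O)C(C)(C)[C@@H]1CO | intermediate (not isolated)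
24 | (1S,5S)-9-benzoyl-6,8-dihydroxy-1-(hydroxymethyl)-2,2-dimethyl-7-(3-methylbut-2-en-1-yl)spiro[4.5]deca-6,8-diene-3,10-dione | O=C1C(C(=O)c2ccccc2)=C(O)C(CC=C(C)C)=C(O)[C@@]13CC(=O)C(C)(C)[C@@H]3CO | intermediate
25 | (2E)-1-bromo-3,7-dimethylocta-2,6-diene (geranyl bromide) | CC(C)=CCC/C(C)=C/CBr | starting material
26 | (1S,5R,7S)-9-benzoyl-7-[(2E)-3,7-dimethylocta-2,6-dien-1-yl]-10-hydroxy-1-(hydroxymethyl)-2,2-dimethyl-7-(3-methylbut-2-en-1-yl)spiro[4.5]dec-9-ene-3,6,8-trione | CC(C)=CCC/C(C)=C/C[C@]1(CC=C(C)C)C(=O)C(C(=O)c2ccccc2)=C(O)[C@@]3(C1=O)CC(=O)C(C)(C)[C@@H]3CO | intermediate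
27 | (1S,5R,7S)-9-benzoyl-7-[(2E)-3,7-dimethylocta-2,6-dien-1-yl]-10-hydroxy-2,2-dimethyl-7-(3-methylbut-2-en-1-yl)-3,6,8-trioxospiro[4.5]dec-9-ene-1-carbaldehyde | CC(C)=CCC/C(C)=C/C[C@]1(CC=C(C)C)C(=O)C(C(=O)c2ccccc2)=C(O)[C@@]3(C1=O)CC(=O)C(C)(C)[C@@H]3C=O | intermediate
28 | cage carbinol: 30 with a hydroxyl on the bridge CH2 next to the ring-fusion CH | CC(C)=CCC/C(C)=C/C[C@@]12C[C@H]3[C@@H](O)[C@H]4C(C)(C)C(=O)C[C@]4(C1=O)C(=O)[C@@](C(=O)c1ccccc1)(C2=O)C3(C)C | intermediate
29 | O-phenyl thionocarbonate of 28 | CC(C)=CCC/C(C)=C/C[C@@]12C[C@H]3[C@@H](OC(=S)Oc5ccccc5)[C@H]4C(C)(C)C(=O)C[C@]4(C1=O)C(=O)[C@@](C(=O)c1ccccc1)(C2=O)C3(C)C | intermediate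
30 | CNP0110281.1 | CC(C)=CCC/C(C)=C/C[C@@]12C[C@H]3C[C@H]4C(C)(C)C(=O)C[C@]4(C1=O)C(=O)[C@@](C(=O)c1ccccc1)(C2=O)C3(C)C | target

## Step count and risks

Total step count: 17. Longest linear sequence: 15 steps (1 to 30 through steps 1–3, 5–10 and 12–17); steps 4 and 11 are side branches.

**Step 5 (key step).**
- Most likely to go wrong: loss of configurational purity at the α-carbon, either by iminium–enamine equilibration of 10 before hydrolysis or by incomplete face discrimination with so small a keteniminium substituent. The Lewis-basic acetal oxygens of an inductively deactivated alkene may also consume the keteniminium ion.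
- Fallback, from 8 back to 11: the alkene is combined with dichloroketene (Cl3CCOCl, Zn(Cu), Et2O) to give 1,1-dichloro-7,7-dimethyl-6,8-dioxaspiro[3.5]nonan-2-one F1. Reductive dechlorination (Zn, AcOH) gives the symmetrical 7,7-dimethyl-6,8-dioxaspiro[3.5]nonan-2-one F2, whose two α-CH2 groups are homotopic. An enamine-catalysed aldol reaction with aqueous formaldehyde (proline-type catalyst, antipode chosen to give the S ketone) gives (1S)-1-(hydroxymethyl)-7,7-dimethyl-6,8-dioxaspiro[3.5]nonan-2-one F3, and silylation (TBDPSCl, imidazole) returns to 11. The ring is still made by a (2+2) addition to the same alkene, but the stereocentre is introduced afterwards on an achiral ketone.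

**Step 7.**
- Most likely to go wrong: interception of the tertiary cation by a dioxane oxygen, or opening of the acetal before the shift so that a free hydroxyl closes a tetrahydrofuran. Less likely, the CH2 carbon migrates in place of the substituted one, since the β-silyloxy group lowers the migratory aptitude of the CH.
- Fallback, from 11 back to 15: addition of 2-lithio-2-(methylselanyl)propane (from 2,2-bis(methylselanyl)propane and n-BuLi) gives the β-hydroxy selenide (1S,2S)-1-({[tert-butyl(diphenyl)silyl]oxy}methyl)-7,7-dimethyl-2-[2-(methylselanyl)propan-2-yl]-6,8-dioxaspiro[3.5]nonan-2-ol F4. AgBF4 on alumina in CH2Cl2 removes the selanyl group with concurrent ring enlargement under aprotic conditions to give 14, here isolated, and PPTS in MeOH then gives 15.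

**Step 12.**
- Most likely to go wrong: attack of the dianion on the methyl ester or on incompletely enolised cyclopentanone in place of the lactone, which would give the spiro epimer or a tertiary alcohol. The Dieckmann closure onto the hindered ester may also stall.
- Fallback, from 16 back to 24: HF·pyridine gives the lactone acid (3aR,6aS)-6,6-dimethyl-3,5-dioxohexahydro-1H-cyclopenta[c]furan-3a-carboxylic acid F5, and (COCl)2 gives its acid chloride F6. C-Acylation of 22 at its central carbon (MgCl2, pyridine, CH2Cl2) gives the triacylmethane F7, in which the benzoyl-bearing carbon is already bonded to the carbonyl trans to the lactone. LiN(iPr)2 (3.5 equiv) then deprotonates the terminal CH2, which closes onto the lactone in an intramolecular Claisen condensation to give 24. The order of the two bond formations is reversed, so the regiochemistry no longer depends on a rate difference.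

**Step 13.**
- Most likely to go wrong: insufficient facial selectivity, because the free hydroxymethyl arm is a small shield. This would give the epimer with geranyl cis to the arm, which would later cyclise through the geranyl alkene. Some O-alkylation is also possible.
- Fallback, from 24 back to 26: silylation (TIPSCl, imidazole; enol silyl ethers cleaved on work-up) gives the triisopropylsilyl ether of 24, F8, in which the arm is far bulkier. Geranylation as in step 13 gives the triisopropylsilyl ether of 26, F9, and HF·pyridine returns 26.

**Step 15.**
- Most likely to go wrong: diversion of the tertiary cation, by capture at an enolate oxygen to give a pyran enol ether or by proton loss to the isopropenyl ene product, in place of C–C bond formation. Epimerisation of the aldehyde α-centre would also prevent the closure.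

## Further compounds

F1 | step 5 | 1,1-dichloro-7,7-dimethyl-6,8-dioxaspiro[3.5]nonan-2-one | ClC1(Cl)C(=O)CC12COC(C)(C)OC2
F2 | step 5 | 7,7-dimethyl-6,8-dioxaspiro[3.5]nonan-2-one | O=C1CC2(C1)COC(C)(C)OC2
F3 | step 5 | (1S)-1-(hydroxymethyl)-7,7-dimethyl-6,8-dioxaspiro[3.5]nonan-2-one | O=C1CC2(COC(C)(C)OC2)[C@H]1CO
F4 | step 7 | (1S,2S)-1-({[tert-butyl(diphenyl)silyl]oxy}methyl)-7,7-dimethyl-2-[2-(methylselanyl)propan-2-yl]-6,8-dioxaspiro[3.5]nonan-2-ol | C[Se]C(C)(C)[C@]1(O)CC2(COC(C)(C)OC2)[C@H]1CO[Si](c1ccccc1)(c1ccccc1)C(C)(C)C
F5 | step 12 | (3aR,6aS)-6,6-dimethyl-3,5-dioxohexahydro-1H-cyclopenta[c]furan-3a-carboxylic acid | OC(=O)[C@@]12CC(=O)C(C)(C)[C@@H]1COC2=O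
F6 | step 12 | acid chloride of F5 (same spatial arrangement) | ClC(=O)[C@@]12CC(=O)C(C)(C)[C@@H]1COC2=O
F7 | step 12 | triacylmethane: 2-benzoyl-7-methyl-1-(lactone F5 skeleton at its 3a position)oct-6-ene-1,3-dione | CC(C)=CCCC(=O)C(C(=O)c1ccccc1)C(=O)[C@@]12CC(=O)C(C)(C)[C@@H]1COC2=O
F8 | step 13 | triisopropylsilyl ether of 24 | O=C1C(C(=O)c2ccccc2)=C(O)C(CC=C(C)C)=C(O)[C@@]13CC(=O)C(C)(C)[C@@H]3CO[Si](C(C)C)(C(C)C)C(C)C
F9 | step 13 | triisopropylsilyl ether of 26 | CC(C)=CCC/C(C)=C/C[C@]1(CC=C(C)C)C(=O)C(C(=O)c2ccccc2)=C(O)[C@@]3(C1=O)CC(=O)C(C)(C)[C@@H]3CO[Si](C(C)C)(C(C)C)C(C)C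
A1 | alternative 1 | ethyl (2R)-2-(3-benzoyl-2,4,6-trihydroxyphenyl)-3,3-dimethyl-4-oxopentanoate | O=C(c1ccccc1)c2c(O)cc(O)c([C@@H](C(=O)OCC)C(C)(C)C(C)=O)c2O
A2 | alternative 2 | cage carbinol, identical with 28 | CC(C)=CCC/C(C)=C/C[C@@]12C[C@H]3[C@@H](O)[C@H]4C(C)(C)C(=O)C[C@]4(C1=O)C(=O)[C@@](C(=O)c1ccccc1)(C2=O)C3(C)C
A3 | alternative 3 | (4+3) adduct: cyclopentanone-fused bicyclo[4.3.1]decenetrione enol with benzoyl and a 2-(tert-butyldimethylsilyloxy)propan-2-yl group on the ring alkene | [C@@H]12CC(C(C)(C)O[Si](C)(C)C(C)(C)C)=C[C@H]4C(C)(C)C(=O)C[C@]4(C1=O)C(O)=C(C(=O)c1ccccc1)C2=O
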